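Each complex charged stays in the flask in some form, and each exchange takes one incoming ligand from a stock that nothing refills, so the sum of c(starting complex) and what is spare beyond it equals c(incoming ligand) as charged.

| flask | starting complex | incoming ligand | remark | time |
|---|---|---|---|---|
| south | 0.21 M | 0.54 M | run made earlier |  |
| west | 0.81 M | 0.54 M | run made earlier |  |
| midnight | 0.15 M | 0.540 M |  | 4.0 d |
| winter | 0.30 M | 0.540 M |  | 4.0 d |
| autumn | 0.60 M | 0.540 M |  | 4.0 d |

| run | time / d | complex with three exchanged / % | starting complex / % |
|---|---|---|---|
| south | 0.208 | 1.3 | 58.4 |
| south | 0.417 | 1.7 | 32.7 |
| south | 0.833 | 4.6 | 11.5 |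
| south | 1.67 | 7.2 | 3.4 |
| south | 3.00 | 11.4 | 0 |
| west | 0.250 | 0.8 | 55.2 |
| west | 0.625 | 1.9 | 27.2 |
| west | 1.25 | 2.3 | 11.9 |
| west | 2.08 | 0.9 | 5.7 |
| west | 3.00 | 2.7 | 2.9 |

(each reading ± 1 percentage point)

- "hardly changes" means that all values lie within two and a half points (for a concentration: within two and a half percent of the largest)

1. [complex with three exchanged] at the end for midnight, winter, autumn, in this order
2. the course of these numbers from the first flask to the last (falls all the way / hardly changes / rises all the way / rises, then falls / falls, then rises)

In both earlier runs the starting complex goes quickly: south keeps 3.4% at 1.67 d, west 5.7% at 2.08 d. But west has lost 0.787 M of starting complex at 3.00 d, more than the 0.54 M of ligand charged, so not every loss of starting complex takes an incoming ligand. As a rough count I still set one ligand against each complex charged, and the complex with three exchanged needs two more. I call c(incoming ligand) − c(starting complex), as charged, the spare ligand. South has 0.330 M of it, and its product climbs from 4.6% at 0.833 d to 11.4% at 3.00 d, a reading of 0.0314 d⁻¹ of the charge. Dividing by the spare gives 0.0951 M⁻¹ d⁻¹. West has a spare of −0.270 M, and its last readings average 1.97%, which I take as a floor.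

My own reckoning is floor plus this constant times spare times time, as a share of the charge. That gives 0.0252 M for midnight, 0.0333 M for winter and, with a negative spare, 0.0118 M for autumn. The growing part goes as c(starting complex) times the spare, two numbers with a fixed sum, and such a product is greatest when they are equal, at half of c(incoming ligand). The floor adds a part proportional to c(starting complex), so I set the slope of the whole reckoned row to zero. At this ligand charge and this time, that gives the turning charge, the c(starting complex) at which my reckoned row is greatest: 0.296 M, above half of the ligand charge.

The forecast says 0.027 M, 0.032 M, 0.019 M, rises, then falls: “I therefore assume later growth scales with leftover ligand”. Its autumn stands higher than mine.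

The flasks give 0.0260 M, 0.0325 M, 0.0230 M: rises, then falls.

    starting complex + incoming ligand → leaving ligand + complex with one exchanged (k = 0.210 M⁻¹ h⁻¹)
    complex with one exchanged + incoming ligand → leaving ligand + complex with two exchanged (k = 0.0210 M⁻¹ h⁻¹)
    complex with two exchanged + incoming ligand → leaving ligand + complex with three exchanged (k = 0.520 M⁻¹ h⁻¹)
    complex with three exchanged ⇌ isomer of the product (K = 1.30, k = 0.300 h⁻¹)
    leaving ligand + starting complex → side product (k = 0.190 M⁻¹ h⁻¹)

In midnight at 4.00 d, the complex with one exchanged has a half-life of 4.8 d by the second exchange, far longer than the 0.19 d of the complex with two exchanged by the third. At that moment 46.4% of the charge stands in the first form, the resting state, and 1.95% in the second. The row turns at 0.31 M, higher than my 0.296 M. Autumn, with a spare of −0.0600 M, holds 3.84% of product, above my floor, with 7.7% of its ligand left and 36.4% of its charge as side product.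

The data are simulated on assumed constants, and the scatter is random.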